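Assumption: compounds 1 and 5 are catalogue compounds (dihydroisoferulic acid, methyl dihydroferulate), and the target is the trans-(3R,4R) lactone, the absolute configuration of (−)-matairesinol.

## Retrosynthetic overview

1. Only one ring is made, the γ-lactone, and it is made last: a C9′ carbinol closes onto the C9 ester, the same two carbons joined in the secoisolariciresinol → matairesinol lactonisation. In the same pot C3 equilibrates to trans and the phenol esters are removed.
2. The 2,3-dibenzylsuccinate precursor is cut at C8–C8′: a one-electron oxidative cross-coupling of two C6C3 enolates. This is the lignan 8–8′ coupling done at the enolate level, because the 3-OH/4-OMe ring has no para-phenol to carry a phenoxy radical to C8.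
3. An (S)-4-benzyloxazolidinone on the isovanillyl half plays the role of the dirigent protein: it fixes C8′ (the non-epimerisable C4 of the lactone) and marks that carbonyl as the one to be reduced.
4. The halves are dihydroisoferulic acid and methyl dihydroferulate, with the phenols masked as pivalates by the same reagent that activates the acid.

## Route

Step 1
Reactants: 1 3-(3-hydroxy-4-methoxyphenyl)propanoic acid; 2 (S)-4-benzyloxazolidin-2-one
Product: 4 (S)-4-benzyl-3-{3-[4-methoxy-3-(pivaloyloxy)phenyl]propanoyl}oxazolidin-2-one, via mixed pivalic anhydride 3 (not isolated)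
Conditions: PivCl (2.1 equiv), Et3N (3.5 equiv), THF, −20 → 0 °C; then LiCl (1 equiv), 2 (0.95 equiv), rt
Reagents that add atoms: pivaloyl chloride, CC(C)(C)C(=O)Cl
Why: One-pot mixed-anhydride N-acylation of an Evans auxiliary in which PivCl esterifies the phenol and activates the acid, and the LiCl/Et3N-activated oxazolidinone attacks only the unhindered arylpropanoyl carbonyl of 3; no new stereocentre is formed, the (S)-centre comes from 2.

Step 2
Reactants: 5 methyl 3-(4-hydroxy-3-methoxyphenyl)propanoate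
Product: 6 methyl 3-[3-methoxy-4-(pivaloyloxy)phenyl]propanoate
Conditions: PivCl (1.2 equiv), Et3N (1.5 equiv), DMAP (cat.), CH2Cl2, 0 °C → rt
Reagents that add atoms: pivaloyl chloride, CC(C)(C)C(=O)Cl
Why: DMAP-catalysed O-acylation of the phenol; the aryl pivalate has no α-hydrogens and a shielded carbonyl, so it should tolerate LDA and enolates at −78 °C, and it is later removed by the methoxide used in step 4.

Step 3
Reactants: 4 (S)-4-benzyl-3-{3-[4-methoxy-3-(pivaloyloxy)phenyl]propanoyl}oxazolidin-2-one; 6 methyl 3-[3-methoxy-4-(pivaloyloxy)phenyl]propanoate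
Product: 9 methyl (3R)-4-[(4S)-4-benzyl-2-oxooxazolidin-3-yl]-3-[4-methoxy-3-(pivaloyloxy)benzyl]-2-[3-methoxy-4-(pivaloyloxy)benzyl]-4-oxobutanoate (C2 epimer mixture), via lithium imide enolate 7 (not isolated), via lithium ester enolate 8 (not isolated)
Conditions: 4 : 6 = 1 : 1.5, LDA (2.6 equiv), THF, −78 °C, 30 min; then Fe(acac)3 (2.6 equiv), −78 °C → rt
Reagents that add atoms: none
Why: Oxidative enolate heterocoupling (Baran-type Fe(III) single-electron oxidation within the mixed lithium enolate aggregate), where the imide and ester enolates differ enough in oxidation potential and aggregation for cross-coupling to beat homo-coupling; the chelated Z-enolate 7 of the (S)-benzyl imide reacts on the face away from the benzyl group (same sense as an Evans alkylation), setting the imide α-carbon (future C4) as R, while the ester α-carbon (future C3) forms as a mixture that is corrected in step 4.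

Step 4
Reactants: 9 methyl (3R)-4-[(4S)-4-benzyl-2-oxooxazolidin-3-yl]-3-[4-methoxy-3-(pivaloyloxy)benzyl]-2-[3-methoxy-4-(pivaloyloxy)benzyl]-4-oxobutanoate (C2 epimer mixture)
Product: 12 (3R,4R)-3-(4-hydroxy-3-methoxybenzyl)-4-(3-hydroxy-4-methoxybenzyl)dihydrofuran-2(3H)-one, via hydroxy ester 10 (not isolated), via bis-pivalate lactone 11 (not isolated)
Conditions: LiBH4, MeOH (1.3 equiv each), THF, 0 °C; aq NH4Cl, crude; then NaOMe (6 equiv), MeOH, rt → 50 °C (argon); then 2 M HCl to pH 1, rt
Reagents that add atoms: none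
Why: Reductive removal of the Evans auxiliary (LiBH4 reduces the exocyclic imide carbonyl faster than the methyl ester) gives the C9′ carbinol, which lactonises onto the C9 ester, and NaOMe then methanolyses both aryl pivalates and epimerises the only acidic stereocentre, C3, to the thermodynamically favoured trans (3R,4R) lactone; C4 has no acidic hydrogen and is untouched, and acidification re-closes any ring-opened hydroxy ester.

## Compound list

1 | 3-(3-hydroxy-4-methoxyphenyl)propanoic acid | COc1ccc(CCC(=O)O)cc1O | starting material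
2 | (S)-4-benzyloxazolidin-2-one | O=C1N[C@@H](Cc2ccccc2)CO1 | starting material
3 | 3-[4-methoxy-3-(pivaloyloxy)phenyl]propanoic pivalic anhydride | COc1ccc(CCC(=O)OC(=O)C(C)(C)C)cc1OC(=O)C(C)(C)C | intermediate (not isolated)
4 | (S)-4-benzyl-3-{3-[4-methoxy-3-(pivaloyloxy)phenyl]propanoyl}oxazolidin-2-one | COc1ccc(CCC(=O)N2[C@@H](Cc3ccccc3)COC2=O)cc1OC(=O)C(C)(C)C | intermediate
5 | methyl 3-(4-hydroxy-3-methoxyphenyl)propanoate | COC(=O)CCc1ccc(O)c(OC)c1 | starting material
6 | methyl 3-[3-methoxy-4-(pivaloyloxy)phenyl]propanoate | COC(=O)CCc1ccc(OC(=O)C(C)(C)C)c(OC)c1 | intermediate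
7 | lithium (Z)-enolate of 4 | COc1ccc(C/C=C(\O[Li])N2[C@@H](Cc3ccccc3)COC2=O)cc1OC(=O)C(C)(C)C | intermediate (not isolated)
8 | lithium enolate of 6 (geometry not specified) | COC(O[Li])=CCc1ccc(OC(=O)C(C)(C)C)c(OC)c1 | intermediate (not isolated)
9 | methyl (3R)-4-[(4S)-4-benzyl-2-oxooxazolidin-3-yl]-3-[4-methoxy-3-(pivaloyloxy)benzyl]-2-[3-methoxy-4-(pivaloyloxy)benzyl]-4-oxobutanoate (C2 epimer mixture) | COC(=O)C(Cc1ccc(OC(=O)C(C)(C)C)c(OC)c1)[C@@H](Cc1ccc(OC)c(OC(=O)C(C)(C)C)c1)C(=O)N1[C@@H](Cc2ccccc2)COC1=O | intermediate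
10 | methyl (3R)-4-hydroxy-3-[4-methoxy-3-(pivaloyloxy)benzyl]-2-[3-methoxy-4-(pivaloyloxy)benzyl]butanoate (C2 epimer mixture) | COC(=O)C(Cc1ccc(OC(=O)C(C)(C)C)c(OC)c1)[C@@H](Cc1ccc(OC)c(OC(=O)C(C)(C)C)c1)CO | intermediate (not isolated)
11 | (4R)-4-[4-methoxy-3-(pivaloyloxy)benzyl]-3-[3-methoxy-4-(pivaloyloxy)benzyl]dihydrofuran-2(3H)-one (C3 epimer mixture) | O=C1OC[C@H](Cc2ccc(OC)c(OC(=O)C(C)(C)C)c2)C1Cc3ccc(OC(=O)C(C)(C)C)c(OC)c3 | intermediate (not isolated)
12 | (3R,4R)-3-(4-hydroxy-3-methoxybenzyl)-4-(3-hydroxy-4-methoxybenzyl)dihydrofuran-2(3H)-one | COc1ccc(C[C@H]2COC(=O)[C@@H]2Cc2ccc(O)c(OC)c2)cc1O | target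

## Step count and risks

Total step count: 4. Longest linear sequence: 3 (1 → 4 → 9 → 12, or 5 → 6 → 9 → 12).

**Step 3 (most likely to fail).** The risks are homodimers of 4 or 6, pivaloyl transfer from an aryl pivalate to an enolate, and a modest yield. The fallback sets out from 4 and comes back at 11; it builds the C8–C8′ framework by two enolate alkylations instead of one oxidative coupling. NaHMDS (THF, −78 °C) converts 4 into the sodium (Z)-enolate of 4 F1, which tert-butyl bromoacetate alkylates on the face away from the auxiliary benzyl group to give tert-butyl (3R)-4-[(4S)-4-benzyl-2-oxooxazolidin-3-yl]-3-[4-methoxy-3-(pivaloyloxy)benzyl]-4-oxobutanoate F2. LiBH4/MeOH (THF, 0 °C; the tert-butyl ester is inert) gives tert-butyl (3R)-4-hydroxy-3-[4-methoxy-3-(pivaloyloxy)benzyl]butanoate F3, which TFA in CH2Cl2 closes to (4R)-4-[4-methoxy-3-(pivaloyloxy)benzyl]dihydrofuran-2(3H)-one F4. Separately, bought vanillyl alcohol is acylated at the phenol only (PivCl, aq NaOH/CH2Cl2, 0 °C) to 4-(hydroxymethyl)-2-methoxyphenyl pivalate F5 and brominated (PBr3, Et2O, 0 °C) to 4-(bromomethyl)-2-methoxyphenyl pivalate F6. LiHMDS (THF, −78 °C) turns F4 into the lithium lactone enolate F7, which F6 alkylates anti to the C4 substituent to give the trans (3R,4R) epimer of 11. The methoxide/HCl stage of step 4 then gives 12.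

**Step 4.** The risks are over-reduction of the methyl ester or the lactone to the diol, endocyclic opening of the hindered oxazolidinone, and incomplete convergence to trans. The fallback sets out from 9 and comes back at 10; it removes the auxiliary by hydrolysis and brings C9′ to the alcohol level with an electrophilic reductant. LiOH/H2O2 (THF/H2O, 0 °C; Na2SO3 quench) cleaves the imide to (2R)-4-methoxy-2-[4-methoxy-3-(pivaloyloxy)benzyl]-3-[3-methoxy-4-(pivaloyloxy)benzyl]-4-oxobutanoic acid F8. BH3·SMe2 (THF, 0 °C → rt) reduces the free acid in the presence of the methyl ester and aryl pivalates to give hydroxy ester 10, which enters the methoxide/HCl stage of step 4.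

**Step 1.** The risks are acylation of the free phenol by the mixed anhydride (oligoesters) and N-pivaloylation of 2. The fallback sets out from 1 and comes back at 4; it separates protection from acylation and uses an acid chloride. PivCl (2.2 equiv)/pyridine followed by aqueous hydrolysis of the mixed anhydride 3 gives 3-[4-methoxy-3-(pivaloyloxy)phenyl]propanoic acid F9. Oxalyl chloride/cat. DMF (CH2Cl2) gives 3-[4-methoxy-3-(pivaloyloxy)phenyl]propanoyl chloride F10, which acylates 2 (Et3N, cat. DMAP, CH2Cl2, 0 °C → rt) to give 4.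

## Further compounds

F1 | step 3 | sodium (Z)-enolate of 4 | COc1ccc(C/C=C(\O[Na])N2[C@@H](Cc3ccccc3)COC2=O)cc1OC(=O)C(C)(C)C
F2 | step 3 | tert-butyl (3R)-4-[(4S)-4-benzyl-2-oxooxazolidin-3-yl]-3-[4-methoxy-3-(pivaloyloxy)benzyl]-4-oxobutanoate | CC(C)(C)OC(=O)C[C@@H](Cc1ccc(OC)c(OC(=O)C(C)(C)C)c1)C(=O)N1[C@@H](Cc2ccccc2)COC1=O
F3 | step 3 | tert-butyl (3R)-4-hydroxy-3-[4-methoxy-3-(pivaloyloxy)benzyl]butanoate | CC(C)(C)OC(=O)C[C@@H](Cc1ccc(OC)c(OC(=O)C(C)(C)C)c1)CO
F4 | step 3 | (4R)-4-[4-methoxy-3-(pivaloyloxy)benzyl]dihydrofuran-2(3H)-one | O=C1C[C@@H](Cc2ccc(OC)c(OC(=O)C(C)(C)C)c2)CO1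
F5 | step 3 | 4-(hydroxymethyl)-2-methoxyphenyl pivalate | COc1cc(CO)ccc1OC(=O)C(C)(C)C
F6 | step 3 | 4-(bromomethyl)-2-methoxyphenyl pivalate | COc1cc(CBr)ccc1OC(=O)C(C)(C)C
F7 | step 3 | lithium enolate of F4 | [Li]OC1=C[C@@H](Cc2ccc(OC)c(OC(=O)C(C)(C)C)c2)CO1
F8 | step 4 | (2R)-4-methoxy-2-[4-methoxy-3-(pivaloyloxy)benzyl]-3-[3-methoxy-4-(pivaloyloxy)benzyl]-4-oxobutanoic acid (C3 epimer mixture) | COC(=O)C(Cc1ccc(OC(=O)C(C)(C)C)c(OC)c1)[C@@H](Cc1ccc(OC)c(OC(=O)C(C)(C)C)c1)C(=O)O
F9 | step 1 | 3-[4-methoxy-3-(pivaloyloxy)phenyl]propanoic acid | COc1ccc(CCC(=O)O)cc1OC(=O)C(C)(C)C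
F10 | step 1 | 3-[4-methoxy-3-(pivaloyloxy)phenyl]propanoyl chloride | COc1ccc(CCC(=O)Cl)cc1OC(=O)C(C)(C)C
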